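## Structural features

The target is a heliangolide-type germacranolide (germacrane numbering is used throughout): a ten-membered carbocycle C1–C10 in which an oxygen atom bridges C10 and the hemiketal carbon C3, so that the core is an 11-oxabicyclo[6.2.1]undecadiene made of a 2,5-dihydrofuran-2-ol (O, C3, C2=C1, C10) and a nine-membered ring spanned by the six-carbon bridge C4–C9. The carbocycle carries the cis C1=C2 bond inside the dihydrofuran, a trisubstituted 4Z double bond (methyl C15 on C4), an α-methylene-γ-butyrolactone trans-fused at C6/C7 (O–C12(=O)–C11(=C13)) and, on C8, a (Z)-2-(acetoxymethyl)but-2-enoate. There are five stereocenters: the contiguous triad C6(R)/C7(R)/C8(R), the quaternary carbinol carbon C10(R) that stands 1,3 to C8 and is remote from C6 and C7, and C3(R), which is not independent because the six-carbon bridge can span the dihydrofuran only cis. Fragile groups are the exocyclic methylene lactone (Michael acceptor, exo-to-endo isomerization, translactonization toward O8), the tertiary hemiketal (in equilibrium with a (Z)-γ-hydroxy dienone), the angelate-type Z side chain with its allylic acetate (ionized by zerovalent palladium), and the 4Z alkene. The real difficulty is the strained, doubly unsaturated ten-membered ring that carries the bridgehead hemiketal, together with the relation between the C6–C8 triad and the remote C10 center, for which no ring template exists before the macrocycle is closed. The key step exploits the bridgehead C3: it bears no hydrogen, is at the ketone oxidation level, and its three ring bonds end at two alkenyl carbons (C2, C4) and at a hydroxyl oxygen that sits γ to it across a cis double bond, so C3 can be supplied as carbon monoxide between two alkenyl termini and the oxygen bridge then closes by itself.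

## Logic of the disconnections

In one sentence: the oxa-bridged ten-membered core is closed by a carbonylative Stille macrocyclization of the open-chain iodide/stannane 19, in which carbon monoxide becomes the hemiketal bridgehead C3.

**23 ⇐ 22 ⇐ 21.** The O–acetyl bond of the side chain is cut, and the oxygen is carried as a silyl ether. The 2-(acyloxymethyl)enoate is an allylic ester that zerovalent palladium would ionize, so the acetate cannot be present in the key step. There is no skeletal gain; the gain is compatibility. The forward steps must cleave a primary silyl ether without opening the hemiketal and must acetylate a primary allylic hydroxyl beside the tertiary hemiketal hydroxyl.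

**21 ⇐ 20 ⇐ 19 (key).** All three ring bonds of the bridgehead are cut: C3–O(C10), C2–C3 and C3–C4. C3 leaves as carbon monoxide. The bicycle falls apart into an open chain that ends in a (Z)-alkenyl iodide (C4) and a (Z)-alkenylstannane (C2) with a free C10 hydroxyl. This removes both rings of the core, the C3 stereocenter and the need to carry a ketone or a masked hemiketal. The forward step must keep both Z geometries, insert carbon monoxide before the two termini couple directly, and close a ring in preference to chains.

**19 ⇐ 14 + 18.** The C8–O acyl bond is cut with inversion at C8. The union that makes 14 is expected to deliver the C8 epimer of the target series, so the side chain is put on by a displacement that corrects C8 and acylates in one operation. The forward step must displace a hindered secondary oxygen without elimination toward C7 and without isomerizing the Z acid.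

**14 ⇐ 8 + 13.** The C7–C8 bond is cut. An allylmetal generated at C13 of 8 attacks the aldehyde carbon of 13 through C7; this forms the bond, unveils the exocyclic methylene and sets C7 and C8 in one event. The two halves carry one stereocenter each (C6 in 8, C10 in 13), so the remote C6–C8/C10 relation is fixed by choosing enantiomers rather than by induction. The forward step must attack anti to the C6 substituent and must tolerate an alkenyl iodide and an alkenylstannane.

**8 ⇐ 7 ⇐ 5 ⇐ 3 + 4; 3 ⇐ 2 ⇐ 1.** The C13–Br bond, then C11–C13 together with the lactone C–O bond, then C6–C7 are cut. The butenolide comes from a γ-hydroxy ynoate by 1,4-hydroalumination, capture by formaldehyde and lactonization; the ynoate comes from an enal and an alkynoate by a catalytic enantioselective alkynylation that sets C6. The enal comes in two steps from a propargylic alcohol, which fixes the 4Z geometry with iodine in place for the key step.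

**13 ⇐ 12 ⇐ 10 ⇐ 9.** The C2–Sn bond and the hydrogens at C1 and C9 are removed, then the epoxide oxygen. A catalytic asymmetric epoxidation of an enynol sets C10; one hydride reagent then opens the epoxide at C9 and reduces the alkyne trans, so that the Z-stannane is made before any step that it would not survive is over. The forward steps must deliver hydride to C9 and not to the alkyne terminus.

**18 ⇐ 17 ⇐ 16 ⇐ 15.** The C–CH2O bond at the α-carbon of an alkynoate is cut. A syn hydroalumination and capture by formaldehyde gives the angelate-type Z geometry, which is the less stable one and is not available from allylic transposition chemistry.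

## Other disconnections considered

**Alternative 1:** the first that comes to mind. Cut C6–C7: an intramolecular allylation with divalent chromium (CrCl2) of the seco aldehyde/allylic bromide A1, in which a 2-(bromomethyl)acrylate adds to the C6 aldehyde and closes the ten-membered ring and the lactone together. The chosen plan is preferred because in A1 the two stereocenters C6 and C7 are created in the ring-closing event, where the topicity (trans lactone, relation to C8) is decided by a macrocyclic transition state that cannot be predicted with confidence. In addition, A1 must carry C3 as a mixed ketal and a Z enal that isomerizes easily, which costs protecting steps. In the chosen plan C6–C8 are set in an open chain by a ring-templated transition state, and the ring closure creates no independent stereocenter.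

**Alternative 2:** cut C1=C2: ring-closing metathesis of the divinyl ketone/vinyl carbinol A2. The chosen plan is preferred for three reasons. The metathesis has to join an electron-poor vinyl ketone and a hindered tertiary allylic carbinol and must give the Z olefin with no control element other than ring strain. The exocyclic methylene and the side-chain alkene are competing partners. A2 is itself most directly made from the same alkenyl iodide by a carbonylative coupling, so this route is longer by one step and puts a polymerizable cross-conjugated ketone in front of the ring closure.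

**Alternative 3:** biomimetic. Cut C10–O: a Schenck ene reaction of singlet oxygen with the 3-oxo-1(10),4-dienolide A3 to give the 10-hydroperoxy (1E)-enone A4, followed by reduction, E-to-Z photoisomerization and hemiketal closure. The chosen plan is preferred because A3 is itself a ten-membered ring that needs its own closure, so nothing is simplified. Regioselectivity (hydrogen abstraction at C2, C9 or C14) and facial selectivity at C10 are not controlled in a flexible ring. The E enone expected in A4 needs a photochemical step in the presence of three other chromophores.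

Key step: step 14

Remarks: (i) Germacrane numbering (C1–C15) is used for all intermediates. (ii) In step 3 the ligand is 2,6-bis{[(S)-2-(hydroxydiphenylmethyl)pyrrolidin-1-yl]methyl}-4-methylphenol ((S,S)-ProPhenol); it is assumed to give the 4R alcohol, and if the sense is opposite the (R,R)-ligand is used. (iii) The pure E isomer of 9 is taken as the commercial material.

## Steps

Step 1
Reactants: 1 but-2-yn-1-ol
Product: 2 (2Z)-3-iodobut-2-en-1-ol
Conditions: NaAlH2(OCH2CH2OMe)2, THF, 0 °C to rt; then I2, −78 °C to 0 °C
Reagents that add atoms: iodine, [I][I]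
Why: Hydroxyl-directed trans-hydroalumination of a propargylic alcohol puts hydride on C2 and aluminium on C3 in a five-membered alkoxyalanate; iodinolysis with retention should give the Z iodide, which fixes the 4Z geometry of the target with iodine cis to the future C6.

Step 2
Reactants: 2 (2Z)-3-iodobut-2-en-1-ol
Product: 3 (2Z)-3-iodobut-2-enal
Conditions: MnO2, CH2Cl2, rt, dark; used at once
Reagents that add atoms: none
Why: Allylic oxidation with MnO2 is neutral and heterogeneous, so the Z β-iodo enal should form without isomerization if it is kept cold and dark.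

Step 3
Reactants: 3 (2Z)-3-iodobut-2-enal; 4 methyl propiolate
Product: 5 methyl (4R,5Z)-4-hydroxy-6-iodohept-5-en-2-ynoate
Conditions: (S,S)-ProPhenol (20 mol %), ZnMe2 (3 equiv), Ph3PO (40 mol %), toluene, 4 °C
Reagents that add atoms: none
Why: Zinc/ProPhenol-catalysed enantioselective alkynylation of an α,β-unsaturated aldehyde; the dinuclear zinc catalyst binds aldehyde and zinc acetylide and sets C6, the only stereocenter of this fragment, by catalyst control.

Step 4
Reactants: 5 methyl (4R,5Z)-4-hydroxy-6-iodohept-5-en-2-ynoate
Product: 7 (5S)-3-(hydroxymethyl)-5-[(1Z)-2-iodoprop-1-en-1-yl]furan-2(5H)-one, via open-chain diol ester 6 (not isolated)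
Conditions: AlH(iBu)2 (2.3 equiv), N-methylmorpholine N-oxide, THF, 0 °C; then (CH2O)n, 0 °C to rt; 1 M HCl work-up
Reagents that add atoms: formaldehyde (from paraformaldehyde), C=O
Why: 1,4-Hydroalumination of the ynoate (vinylalumination) gives an α-aluminio acrylate that adds to formaldehyde at C11 from the side of the β-hydrogen, so the ester ends cis to C6 (2Z) and 6 lactonizes on work-up; C6 is not touched (its descriptor changes only because the priorities change).

Step 5
Reactants: 7 (5S)-3-(hydroxymethyl)-5-[(1Z)-2-iodoprop-1-en-1-yl]furan-2(5H)-one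
Product: 8 (5S)-3-(bromomethyl)-5-[(1Z)-2-iodoprop-1-en-1-yl]furan-2(5H)-one
Conditions: CBr4, PPh3, CH2Cl2, 0 °C
Reagents that add atoms: carbon tetrabromide, BrC(Br)(Br)Br
Why: Appel bromination of a primary allylic alcohol under neutral conditions; no base is present that could remove the acidic γ-hydrogen at C6.

Step 6
Reactants: 9 (2E)-3-methylpent-2-en-4-yn-1-ol
Product: 10 [(2S,3S)-3-ethynyl-3-methyloxiran-2-yl]methanol
Conditions: Ti(OiPr)4 (10 mol %), L-(+)-diethyl tartrate (12 mol %), tBuOOH, 4 Å molecular sieves, CH2Cl2, −20 °C
Reagents that add atoms: tert-butyl hydroperoxide, CC(C)(C)OO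
Why: Sharpless asymmetric epoxidation of a trisubstituted E allylic alcohol; L-(+)-tartrate delivers oxygen to the face that gives the (2S,3S)-epoxide, which sets the quaternary C10.

Step 7
Reactants: 10 [(2S,3S)-3-ethynyl-3-methyloxiran-2-yl]methanol
Product: 12 (3R,4Z)-3-methyl-5-(tributylstannyl)pent-4-ene-1,3-diol, via alkynediol alkoxyalanate 11 (not isolated)
Conditions: NaAlH2(OCH2CH2OMe)2 (3.5 equiv), THF, 0 °C to rt; then Bu3SnOTf, −78 °C to 0 °C
Reagents that add atoms: tributyltin trifluoromethanesulfonate, CCCC[Sn](CCCC)(CCCC)OS(=O)(=O)C(F)(F)F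
Why: Two hydroxyl-directed alanate reactions in sequence: the primary alkoxyalanate delivers hydride to C9 (1,3-diol-selective opening of a 2,3-epoxy alcohol), then the tertiary propargylic alkoxyalanate adds hydride to C1 and aluminium to C2 trans; the tin triflate replaces aluminium with retention to give the Z stannane, and C10 keeps its C–O bond and configuration.

Step 8
Reactants: 12 (3R,4Z)-3-methyl-5-(tributylstannyl)pent-4-ene-1,3-diol
Product: 13 (3R,4Z)-3-hydroxy-3-methyl-5-(tributylstannyl)pent-4-enal
Conditions: Dess–Martin periodinane, NaHCO3, CH2Cl2, 0 °C; used crude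
Reagents that add atoms: none
Why: Dess–Martin oxidation of the primary alcohol; the tertiary alcohol cannot be oxidized, and the buffered medium should avoid β-elimination or retro-aldol cleavage of the β-hydroxy aldehyde.

Step 9
Reactants: 8 (5S)-3-(bromomethyl)-5-[(1Z)-2-iodoprop-1-en-1-yl]furan-2(5H)-one; 13 (3R,4Z)-3-hydroxy-3-methyl-5-(tributylstannyl)pent-4-enal
Product: 14 (4R,5S)-4-[(1S,3R,4Z)-1,3-dihydroxy-3-methyl-5-(tributylstannyl)pent-4-en-1-yl]-5-[(1Z)-2-iodoprop-1-en-1-yl]-3-methylideneoxolan-2-one
Conditions: Zn dust, THF/saturated aqueous NH4Cl (1:1), 0 °C to rt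
Reagents that add atoms: none
Why: Zinc Barbier allylation: the allylzinc from 8 attacks the aldehyde through C7 with allylic transposition, forming C7–C8 and the exocyclic methylene together. C7 is set by attack anti to the C6 alkenyl group on the flat butenolide (6,7-trans); C8 is set by a closed chair transition state in which the ring carbon C6 is locked trans to CH2Zn and the aldehyde substituent is equatorial, away from the lactone carbonyl, which should give 8S (the C8 epimer of the target series) whatever the remote C10 center.

Step 10
Reactants: 15 methyl but-2-ynoate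
Product: 16 methyl (2Z)-2-(hydroxymethyl)but-2-enoate
Conditions: AlH(iBu)2, N-methylmorpholine N-oxide, THF, 0 °C; then (CH2O)n, rt
Reagents that add atoms: formaldehyde (from paraformaldehyde), C=O
Why: Vinylalumination as in step 4: syn 1,4-hydroalumination and capture at the α-carbon from the side of the β-hydrogen should leave the ester cis to the β-methyl, the angelate-type Z geometry.

Step 11
Reactants: 16 methyl (2Z)-2-(hydroxymethyl)but-2-enoate
Product: 17 methyl (2Z)-2-{[(tert-butyldimethylsilyl)oxy]methyl}but-2-enoate
Conditions: TBSCl, imidazole, DMF, rt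
Reagents that add atoms: tert-butyldimethylsilyl chloride, CC(C)(C)[Si](C)(C)Cl
Why: Standard silylation; the silyl ether stands in for the acetate so that no allylic ester meets zerovalent palladium in step 14.

Step 12
Reactants: 17 methyl (2Z)-2-{[(tert-butyldimethylsilyl)oxy]methyl}but-2-enoate
Product: 18 (2Z)-2-{[(tert-butyldimethylsilyl)oxy]methyl}but-2-enoic acid
Conditions: LiOH, THF/MeOH/H2O, 0 °C to rt; then 1 M HCl to pH 4
Reagents that add atoms: lithium hydroxide, [Li+].[OH-]
Why: Saponification at or below room temperature; the silyl ether and the Z geometry should survive cold LiOH.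

Step 13
Reactants: 14 (8S alcohol from step 9); 18 (2Z)-2-{[(tert-butyldimethylsilyl)oxy]methyl}but-2-enoic acid
Product: 19 (1R,3R,4Z)-3-hydroxy-1-{(2S,3R)-2-[(1Z)-2-iodoprop-1-en-1-yl]-4-methylidene-5-oxooxolan-3-yl}-3-methyl-5-(tributylstannyl)pent-4-en-1-yl (2Z)-2-{[(tert-butyldimethylsilyl)oxy]methyl}but-2-enoate
Conditions: PPh3, diisopropyl azodicarboxylate, toluene, 0 °C to rt
Reagents that add atoms: none
Why: Mitsunobu esterification: the secondary C8 hydroxyl is activated as an oxyphosphonium ion and displaced by the carboxylate with inversion (8S to 8R), which corrects the Barbier topicity and installs the side chain in one step; the tertiary C10 hydroxyl does not react.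

Step 14
Reactants: 19 (open-chain alkenyl iodide/alkenylstannane)
Product: 21 (3R,6R,7R,8R,10R)-8-{[(2Z)-2-{[(tert-butyldimethylsilyl)oxy]methyl}but-2-enoyl]oxy}-3-hydroxy-3,10-epoxygermacra-1,4Z,11(13)-trien-12,6-olide, via macrocyclic dienone 20 (not isolated)
Conditions: Pd2(dba)3 (10 mol %), AsPh3 (40 mol %), CO (3 atm), DMF, 50 °C, 1 mM, addition of 19 by syringe pump
Reagents that add atoms: carbon monoxide, [C-]#[O+]
Why: Zerovalent palladium inserts into the C4–I bond with retention, CO inserts to give the C3 acylpalladium, the (Z)-alkenylstannane at C2 transmetalates with retention and reductive elimination forms C2–C3, so that CO becomes C3 of the (1Z,4Z)-dienone 20; the closest known reaction type is the carbonylative Stille ring closure of alkenyl halide/alkenylstannane chains to macrocyclic divinyl ketones. The ten-membered carbocycle closes by reductive elimination from an eleven-membered acyl(alkenyl)palladacycle. The dihydrofuran then closes by 5-exo-trig addition of the C10 hydroxyl to the C3 carbonyl, which the 1Z geometry holds within bonding distance, so 20 should not accumulate. C3 is the only new stereocenter and is fixed by C10, because the six-carbon bridge can span the dihydrofuran only cis and the hemiketal hydroxyl must therefore be exo (3R). The step needs CO insertion to outrun direct coupling; the CO pressure, the slow transmetalation of a Z stannane and the strain of the nine-membered diene that direct coupling would give secure this. It needs ring closure to outrun chain growth; high dilution, the two Z alkenes and the trans lactone, which turn both chain ends toward each other, secure this. The tertiary hydroxyl is too hindered to trap the acylpalladium, and the side chain carries a silyl ether instead of the allylic acetate so that no allylpalladium can form.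

Step 15
Reactants: 21 (silyl ether of the bicyclic hemiketal)
Product: 22 (3R,6R,7R,8R,10R)-3-hydroxy-8-{[(2Z)-2-(hydroxymethyl)but-2-enoyl]oxy}-3,10-epoxygermacra-1,4Z,11(13)-trien-12,6-olide
Conditions: HF·pyridine, pyridine, THF, 0 °C
Reagents that add atoms: none
Why: Buffered fluoride cleavage of a primary silyl ether; the pyridine buffer should protect the hemiketal and the methylene lactone.

Step 16
Reactants: 22 (primary allylic alcohol)
Product: 23 (3R,6R,7R,8R,10R)-8-{[(2Z)-2-(acetoxymethyl)but-2-enoyl]oxy}-3-hydroxy-3,10-epoxygermacra-1,4Z,11(13)-trien-12,6-olide (target, CNP0256971.1)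
Conditions: Ac2O, pyridine, CH2Cl2, 0 °C
Reagents that add atoms: acetic anhydride, CC(=O)OC(C)=O
Why: Acetylation of the primary allylic hydroxyl; without an acyl-transfer catalyst the tertiary hemiketal hydroxyl should not be acylated.

## Compound list

1 | but-2-yn-1-ol | CC#CCO | starting material
2 | (2Z)-3-iodobut-2-en-1-ol | C/C(I)=C/CO | intermediate
3 | (2Z)-3-iodobut-2-enal | C/C(I)=C/C=O | intermediate
4 | methyl propiolate | C#CC(=O)OC | starting material
5 | methyl (4R,5Z)-4-hydroxy-6-iodohept-5-en-2-ynoate | O[C@@H](C#CC(=O)OC)/C=C(/C)I | intermediate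
6 | methyl (2Z,4S,5Z)-4-hydroxy-2-(hydroxymethyl)-6-iodohepta-2,5-dienoate | COC(=O)/C(CO)=C\[C@H](O)/C=C(/C)I | intermediate (not isolated)
7 | (5S)-3-(hydroxymethyl)-5-[(1Z)-2-iodoprop-1-en-1-yl]furan-2(5H)-one | O=C1O[C@@H](C=C1CO)/C=C(/C)I | intermediate
8 | (5S)-3-(bromomethyl)-5-[(1Z)-2-iodoprop-1-en-1-yl]furan-2(5H)-one | O=C1O[C@@H](C=C1CBr)/C=C(/C)I | intermediate
9 | (2E)-3-methylpent-2-en-4-yn-1-ol | C#C/C(C)=C/CO | starting material
10 | [(2S,3S)-3-ethynyl-3-methyloxiran-2-yl]methanol | OC[C@@H]1O[C@@]1(C)C#C | intermediate
11 | (3R)-3-methylpent-4-yne-1,3-diol (present as its alkoxyalanate) | C#C[C@@](C)(CCO)O | intermediate (not isolated)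
12 | (3R,4Z)-3-methyl-5-(tributylstannyl)pent-4-ene-1,3-diol | CCCC[Sn](CCCC)(CCCC)/C=C\[C@@](C)(CCO)O | intermediate
13 | (3R,4Z)-3-hydroxy-3-methyl-5-(tributylstannyl)pent-4-enal | CCCC[Sn](CCCC)(CCCC)/C=C\[C@@](C)(CC=O)O | intermediate
14 | (4R,5S)-4-[(1S,3R,4Z)-1,3-dihydroxy-3-methyl-5-(tributylstannyl)pent-4-en-1-yl]-5-[(1Z)-2-iodoprop-1-en-1-yl]-3-methylideneoxolan-2-one | C=C1C(=O)O[C@H](/C=C(/C)I)[C@H]1[C@@H](O)C[C@@](C)(O)/C=C\[Sn](CCCC)(CCCC)CCCC | intermediate
15 | methyl but-2-ynoate | CC#CC(=O)OC | starting material
16 | methyl (2Z)-2-(hydroxymethyl)but-2-enoate | COC(=O)/C(=C\C)CO | intermediate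
17 | methyl (2Z)-2-{[(tert-butyldimethylsilyl)oxy]methyl}but-2-enoate | COC(=O)/C(=C\C)CO[Si](C)(C)C(C)(C)C | intermediate
18 | (2Z)-2-{[(tert-butyldimethylsilyl)oxy]methyl}but-2-enoic acid | OC(=O)/C(=C\C)CO[Si](C)(C)C(C)(C)C | intermediate
19 | (1R,3R,4Z)-3-hydroxy-1-{(2S,3R)-2-[(1Z)-2-iodoprop-1-en-1-yl]-4-methylidene-5-oxooxolan-3-yl}-3-methyl-5-(tributylstannyl)pent-4-en-1-yl (2Z)-2-{[(tert-butyldimethylsilyl)oxy]methyl}but-2-enoate | C=C1C(=O)O[C@H](/C=C(/C)I)[C@H]1[C@H](OC(=O)/C(=C\C)CO[Si](C)(C)C(C)(C)C)C[C@@](C)(O)/C=C\[Sn](CCCC)(CCCC)CCCC | intermediate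
20 | (1Z,4Z,6R,7R,8R,10R)-8-{[(2Z)-2-{[(tert-butyldimethylsilyl)oxy]methyl}but-2-enoyl]oxy}-10-hydroxy-3-oxogermacra-1,4,11(13)-trien-12,6-olide | C=C1C(=O)O[C@@H]2/C=C(/C)C(=O)/C=C\[C@@](C)(C[C@@H](OC(=O)/C(=C\C)CO[Si](C)(C)C(C)(C)C)[C@@H]12)O | intermediate (not isolated)
21 | (3R,6R,7R,8R,10R)-8-{[(2Z)-2-{[(tert-butyldimethylsilyl)oxy]methyl}but-2-enoyl]oxy}-3-hydroxy-3,10-epoxygermacra-1,4Z,11(13)-trien-12,6-olide | C=C1C(=O)O[C@@H]2/C=C(/C)[C@@]3(O)C=C[C@@](C)(C[C@@H](OC(=O)/C(=C\C)CO[Si](C)(C)C(C)(C)C)[C@@H]12)O3 | intermediate
22 | (3R,6R,7R,8R,10R)-3-hydroxy-8-{[(2Z)-2-(hydroxymethyl)but-2-enoyl]oxy}-3,10-epoxygermacra-1,4Z,11(13)-trien-12,6-olide | C=C1C(=O)O[C@@H]2/C=C(/C)[C@@]3(O)C=C[C@@](C)(C[C@@H](OC(=O)/C(=C\C)CO)[C@@H]12)O3 | intermediate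
23 | (3R,6R,7R,8R,10R)-8-{[(2Z)-2-(acetoxymethyl)but-2-enoyl]oxy}-3-hydroxy-3,10-epoxygermacra-1,4Z,11(13)-trien-12,6-olide | C=C1C(=O)O[C@@H]2/C=C(/C)[C@@]3(O)C=C[C@@](C)(C[C@@H](OC(=O)/C(=C\C)COC(C)=O)[C@@H]12)O3 | target

## Step count and least certain steps

Total: 16 steps. Longest linear sequence: 10 steps (1–5, 9, 13–16).

**Step 14 (key).** Most likely to go wrong: chain growth or protodestannylation outrunning the slow macrocyclic transmetalation, direct coupling without CO insertion, or capture of the acylpalladium by the exocyclic methylene. Fallback (from 19, back at 21): the ring is closed by olefin metathesis at C1=C2 instead. Protodestannylation of 19 (CF3CO2H, CH2Cl2, −20 °C) gives the vinyl carbinol F1. An intermolecular carbonylative Stille coupling of its alkenyl iodide with tributyl(vinyl)stannane (Pd2(dba)3, AsPh3, CO) gives the divinyl ketone F2. Ring-closing metathesis (second-generation Grubbs catalyst, dilute toluene, 80 °C) between the vinyl ketone and the vinyl carbinol gives 20, which closes to 21.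

**Step 9.** Most likely to go wrong: loss of topicity at C8 (open or boat transition states beside the chair, giving both C8 epimers), attack through C13 instead of C7, or reductive loss of bromide. Fallback (from 8 and 13, back at 19): both epimers are funneled to 19 by changing the esterification. If the 8R alcohol F3 forms, it is separated and acylated with retention: 18 is converted with 2,4,6-trichlorobenzoyl chloride and Et3N into the mixed anhydride F4, which acylates F3 (DMAP, toluene) to give 19, while 14 goes through step 13.

**Step 13.** Most likely to go wrong: elimination of the activated C8 oxygen toward C7 (the C7 hydrogen is allylic to the exocyclic methylene), or Z-to-E isomerization of the side-chain acid through reversible phosphine addition. Fallback (from 14, back at 19): a phosphine-free inversion in two stages. 14 is converted into the chloromethanesulfonate F5 (ClCH2SO2Cl, pyridine, 0 °C), which is displaced by the caesium carboxylate F6, made from 18 and Cs2CO3 (18-crown-6, toluene, 50 °C), to give 19.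

**Step 7.** Most likely to go wrong: hydride attack at the alkyne terminus with opening of the propargylic epoxide (allene formation) in competition with directed delivery to C9, incomplete hydroalumination, or protonation in place of stannylation. Fallback (from 10, back at 12): the two events are separated and tin is introduced by a different mechanism. Opening with NaAlH2(OCH2CH2OMe)2 at −20 °C and aqueous work-up gives 11, which is isolated; a radical hydrostannation under kinetic control (Bu3SnH, Et3B, air, toluene, −78 °C) adds tin anti to give 12.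

**Step 4.** Most likely to go wrong: 1,2-reduction of the ester, incomplete 1,4-hydroalumination of the ynoate that carries a free hydroxyl, or loss of the 2Z geometry so that lactonization fails. Fallback (from 3, back at 8): the carboxyl carbon, not C13, is added last. 3 is alkynylated with tert-butyldimethyl(prop-2-yn-1-yloxy)silane under the conditions of step 3 to give the propargylic alcohol F7. Hydroxyl-directed trans-hydroalumination (NaAlH2(OCH2CH2OMe)2, THF) and capture of the alkenylalanate at C11 with methyl chloroformate gives the (2Z)-hydroxy ester F8, which lactonizes to the silyloxymethyl butenolide F9. Ph3PBr2 (CH2Cl2, 0 °C) converts the silyl ether directly into bromide 8.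

## Further compounds

F1 | step 14 | (1R,3R)-3-hydroxy-1-{(2S,3R)-2-[(1Z)-2-iodoprop-1-en-1-yl]-4-methylidene-5-oxooxolan-3-yl}-3-methylpent-4-en-1-yl (2Z)-2-{[(tert-butyldimethylsilyl)oxy]methyl}but-2-enoate | C=C1C(=O)O[C@H](/C=C(/C)I)[C@H]1[C@H](OC(=O)/C(=C\C)CO[Si](C)(C)C(C)(C)C)C[C@@](C)(O)C=C
F2 | step 14 | divinyl ketone: analogue of F1 in which iodine is replaced by a prop-2-enoyl group (C3 ketone between C4 and a vinyl group) | C=C1C(=O)O[C@H](/C=C(/C)C(=O)C=C)[C@H]1[C@H](OC(=O)/C(=C\C)CO[Si](C)(C)C(C)(C)C)C[C@@](C)(O)C=C
F3 | step 9 | (4R,5S)-4-[(1R,3R,4Z)-1,3-dihydroxy-3-methyl-5-(tributylstannyl)pent-4-en-1-yl]-5-[(1Z)-2-iodoprop-1-en-1-yl]-3-methylideneoxolan-2-one (C8 epimer of 14) | C=C1C(=O)O[C@H](/C=C(/C)I)[C@H]1[C@H](O)C[C@@](C)(O)/C=C\[Sn](CCCC)(CCCC)CCCC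
F4 | step 9 | (2Z)-2-{[(tert-butyldimethylsilyl)oxy]methyl}but-2-enoic 2,4,6-trichlorobenzoic anhydride | Clc1cc(Cl)c(C(=O)OC(=O)/C(=C\C)CO[Si](C)(C)C(C)(C)C)c(Cl)c1
F5 | step 13 | chloromethanesulfonate of 14 at the C8 oxygen (8S) | C=C1C(=O)O[C@H](/C=C(/C)I)[C@H]1[C@@H](OS(=O)(=O)CCl)C[C@@](C)(O)/C=C\[Sn](CCCC)(CCCC)CCCC
F6 | step 13 | caesium (2Z)-2-{[(tert-butyldimethylsilyl)oxy]methyl}but-2-enoate | [Cs+].[O-]C(=O)/C(=C\C)CO[Si](C)(C)C(C)(C)C
F0 | step 7 | none | none
F7 | step 4 | (4R,5Z)-1-[(tert-butyldimethylsilyl)oxy]-6-iodohept-5-en-2-yn-4-ol | O[C@@H](C#CCO[Si](C)(C)C(C)(C)C)/C=C(/C)I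
F8 | step 4 | methyl (2Z,4S,5Z)-2-{[(tert-butyldimethylsilyl)oxy]methyl}-4-hydroxy-6-iodohepta-2,5-dienoate | COC(=O)/C(CO[Si](C)(C)C(C)(C)C)=C\[C@H](O)/C=C(/C)I
F9 | step 4 | (5S)-3-{[(tert-butyldimethylsilyl)oxy]methyl}-5-[(1Z)-2-iodoprop-1-en-1-yl]furan-2(5H)-one | O=C1O[C@@H](C=C1CO[Si](C)(C)C(C)(C)C)/C=C(/C)I
A1 | alternative 1 | seco aldehyde/allylic bromide: methyl (2Z)-2-(bromomethyl)-4-[(tert-butyldimethylsilyl)oxy]-5-{5-methoxy-2-methyl-5-[(2Z)-4-oxobut-2-en-2-yl]-2,5-dihydrofuran-2-yl}pent-2-enoate, stereocenters C3, C8, C10 as in the target | O=C/C=C(/C)[C@@]1(OC)C=C[C@@](C)(C[C@@H](O[Si](C)(C)C(C)(C)C)/C=C(\CBr)C(=O)OC)O1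
A2 | alternative 2 | seco divinyl ketone/vinyl carbinol: trans lactone with a (Z)-3-methyl-4-oxohexa-2,5-dien-2-yl group at C6 side (C5=C4(Me)–C3(=O)–CH=CH2), the final ester at C8 and a 10-hydroxy-10-vinyl terminus | C=C1C(=O)O[C@H](/C=C(/C)C(=O)C=C)[C@H]1[C@H](OC(=O)/C(=C\C)COC(C)=O)C[C@@](C)(O)C=C
A3 | alternative 3 | (1(10)E,4Z)-8-{[(2Z)-2-(acetoxymethyl)but-2-enoyl]oxy}-3-oxogermacra-1(10),4,11(13)-trien-12,6-olide | C=C1C(=O)O[C@@H]2/C=C(/C)C(=O)C/C=C(\C)C[C@@H](OC(=O)/C(=C\C)COC(C)=O)[C@@H]12
A4 | alternative 3 | (1E,4Z)-8-{[(2Z)-2-(acetoxymethyl)but-2-enoyl]oxy}-10-hydroperoxy-3-oxogermacra-1,4,11(13)-trien-12,6-olide | C=C1C(=O)O[C@@H]2/C=C(/C)C(=O)/C=C/[C@](C)(OO)C[C@@H](OC(=O)/C(=C\C)COC(C)=O)[C@@H]12
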